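**Retrosynthetic overview**
1. Lactone E is made last: the C3–C14 bond comes from a vinylogous Mannich addition of 3‑methyl‑2‑silyloxyfuran to the C3 iminium ion (decarbonylation of tetracyclic amino acid 15), then face‑selective hydrogenation sets C16.
2. Rings B (azepane) and A (butenolide N,O‑acetal) form together: the amino‑aldehyde 13 closes to a cyclic enamine, which is annulated with pyruvic acid (N–C5, C6–Cα and C5–O bonds).
3. The C9–C9a bond comes from a vinylogous Mannich reaction of a 5‑alkyl‑2‑silyloxyfuran with an L‑pyroglutamate‑derived N‑acyliminium ion; the C11 methyl is set by reductive enolate methylation.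
4. Ring order: C (pyrrolidine, chiral pool) → D (γ‑lactone on C9) → B + A in one operation → E.

Assumption: Stemona‑type locants are used (N4, C5 = N,O‑acetal CH, C6 = butenolide β‑carbon, C7, C8, C9 = spiro carbon, C9a, C1–C3 = pyrrolidine carbons, C11 = methyl‑bearing carbon of the spiro‑lactone, C14/C16 = O–CH and CH(Me) of the side lactone); the target read from the SMILES is 3S,5S,9S,9aS,11R,14S,16S. Compounds 3 and 6 are taken as purchasable.

**Route**

Step 1
Reactants: 1 furan-2(5H)-one
Product: 2 2-(triisopropylsilyloxy)furan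
Conditions: TIPSOTf, Et3N, CH2Cl2, 0 °C
Reagents that add atoms: triisopropylsilyl trifluoromethanesulfonate, CC(C)[Si](C(C)C)(C(C)C)OS(=O)(=O)C(F)(F)F
Why: Soft enolisation/O‑silylation of the butenolide gives the aromatic silyl dienol ether (standard 2‑silyloxyfuran formation); no stereocentre is involved.

Step 2
Reactants: 2 2-(triisopropylsilyloxy)furan; 3 2-(3-bromopropyl)-1,3-dioxolane
Product: 5 2-{3-[5-(triisopropylsilyloxy)furan-2-yl]propyl}-1,3-dioxolane, via 5-lithio-2-(triisopropylsilyloxy)furan 4 (not isolated)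
Conditions: s‑BuLi, TMEDA, THF, −78 → 0 °C; then 3, 0 → 23 °C
Reagents that add atoms: none
Why: Furan α‑lithiation at C5 (the bulky TIPS group suppresses O→C silyl migration) followed by SN2 alkylation with the primary bromide; no stereocentre is involved.

Step 3
Reactants: 6 di-tert-butyl (2S)-5-oxopyrrolidine-1,2-dicarboxylate
Product: 8 di-tert-butyl (2S)-5-methoxypyrrolidine-1,2-dicarboxylate, via hemiaminal 7 (not isolated)
Conditions: LiBEt3H, THF, −78 °C; then MeOH, p‑TsOH·H2O (1.2 equiv), −78 → 23 °C
Reagents that add atoms: methanol, CO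
Why: Super‑Hydride reduces the Boc‑activated lactam carbonyl to the hemiaminal and acid‑catalysed methanolysis gives the N,O‑acetal; the L‑configured C2 is untouched and the C5 epimer mixture does not matter.

Step 4
Reactants: 5 2-{3-[5-(triisopropylsilyloxy)furan-2-yl]propyl}-1,3-dioxolane; 8 di-tert-butyl (2S)-5-methoxypyrrolidine-1,2-dicarboxylate
Product: 9 di-tert-butyl (2S,5S)-5-[(2S)-2-[3-(1,3-dioxolan-2-yl)propyl]-5-oxo-2,5-dihydrofuran-2-yl]pyrrolidine-1,2-dicarboxylate
Conditions: TIPSOTf (10 mol %), CH2Cl2, −78 → −40 °C; chromatography/crystallisation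
Reagents that add atoms: none
Why: Vinylogous Mukaiyama–Mannich reaction in which catalytic silyl triflate ionises the N,O‑acetal in preference to the cyclic dioxolane and the silyloxyfuran attacks through C5, anti to the tert‑butyl ester (2,5‑trans, giving 9aS) and with the threo topicity typical of silyloxyfuran additions to cyclic N‑acyliminium ions (9S); selectivity is expected to be modest and minor diastereomers are separated.

Step 5
Reactants: 9 di-tert-butyl (2S,5S)-5-[(2S)-2-[3-(1,3-dioxolan-2-yl)propyl]-5-oxo-2,5-dihydrofuran-2-yl]pyrrolidine-1,2-dicarboxylate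
Product: 11 di-tert-butyl (2S,5S)-5-[(2S,4R)-2-[3-(1,3-dioxolan-2-yl)propyl]-4-methyl-5-oxooxolan-2-yl]pyrrolidine-1,2-dicarboxylate, via lithium lactone enolate 10 (not isolated)
Conditions: L‑Selectride (1.1 equiv), THF, −78 °C; then MeI (5 equiv), DMPU, −78 → −30 °C
Reagents that add atoms: iodomethane, CI
Why: Conjugate reduction with the trialkylborohydride gives the lactone enolate regiospecifically (reductive alkylation), and methylation occurs anti to the bulky N‑Boc‑pyrrolidinyl group, placing the methyl trans to C9a (11R), the epimer that hydrogenating a 3‑methylbutenolide from its open face would not give.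

Step 6
Reactants: 11 di-tert-butyl (2S,5S)-5-[(2S,4R)-2-[3-(1,3-dioxolan-2-yl)propyl]-4-methyl-5-oxooxolan-2-yl]pyrrolidine-1,2-dicarboxylate; 12 pyruvic acid
Product: 15 (3S,5S,9S,9aS,11R)-tetracyclic butenolide-aminal amino acid, via amino-acid aldehyde 13 (not isolated), via cyclic enamine 14 (not isolated)
Conditions: TFA/CH2Cl2/H2O (10:10:1), 0 → 23 °C; concentrate; then 12 (3 equiv), NaOAc (1.1 equiv), MeCN, 4 Å MS, 23 → 45 °C (0.02 M)
Reagents that add atoms: none
Why: Proposed new method: TFA removes Boc, tert‑butyl ester and dioxolane, the secondary amine condenses with the tethered aldehyde to the seven‑membered enamine (ring B), its β‑carbon C6 adds to the ketone of pyruvic acid, vinylogous loss of water gives the conjugated iminium ion and the (Z)‑carboxylate closes on C5 to the γ‑aminobutenolide (ring A); this closure is reversible and should settle on the 5S epimer, which has C5–O anti to the nitrogen lone pair of the trans‑fused bicycle (H5 trans to H9a); the closest known reactions are the Mannich‑type condensation of aldehydes with glyoxylic acid and secondary amines to 5‑amino‑2(5H)‑furanones and proline‑type enamine aldol additions to α‑keto acids.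

Step 7
Reactants: 16 3-methylfuran-2(5H)-one
Product: 17 3-methyl-2-(triisopropylsilyloxy)furan
Conditions: TIPSOTf, Et3N, CH2Cl2, 0 °C
Reagents that add atoms: triisopropylsilyl trifluoromethanesulfonate, CC(C)[Si](C(C)C)(C(C)C)OS(=O)(=O)C(F)(F)F
Why: Same silyl dienol ether formation as in step 1; no stereocentre is involved.

Step 8
Reactants: 15 (3S,5S,9S,9aS,11R)-tetracyclic butenolide-aminal amino acid; 17 3-methyl-2-(triisopropylsilyloxy)furan
Product: 19 (3S,5S,9S,9aS,11R,14S)-15,16-didehydro target, via C3 iminium chloride 18 (not isolated)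
Conditions: POCl3 (5 equiv), DMF, 23 °C (CO evolution); then 17 (2 equiv), −20 → 23 °C; aq. NaHCO3 work‑up
Reagents that add atoms: none
Why: Rapoport‑type decarbonylation of the tertiary α‑amino acid chloride gives the C3 iminium ion, and vinylogous Mannich addition of the silyloxyfuran through C5 occurs anti to the C9 spiro‑lactone (2,5‑trans, 3S) with threo topicity (14S), as in the analogous additions to bicyclic pyrrolo‑azepinium ions.

Step 9
Reactants: 19 (3S,5S,9S,9aS,11R,14S)-15,16-didehydro target
Product: 20 CNP0155196.1 (3S,5S,9S,9aS,11R,14S,16S)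
Conditions: H2 (1 atm), 5% Rh/Al2O3, EtOAc–AcOH (20:1), 23 °C
Reagents that add atoms: none
Why: Heterogeneous hydrogenation adds H2 to the trisubstituted butenolide from the face opposite the C14 substituent, giving the cis α‑methyl‑γ‑lactone (16S), while the tetrasubstituted butenolide A and its allylic N,O‑acetal are left alone under neutral, low‑pressure conditions.

**Compound list**
1 | furan-2(5H)-one | O=C1OCC=C1 | starting material
2 | 2-(triisopropylsilyloxy)furan | CC(C)[Si](C(C)C)(C(C)C)Oc1ccco1 | intermediate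
3 | 2-(3-bromopropyl)-1,3-dioxolane | BrCCCC1OCCO1 | starting material
4 | 5-lithio-2-(triisopropylsilyloxy)furan | [Li]c1ccc(O[Si](C(C)C)(C(C)C)C(C)C)o1 | intermediate
5 | 2-{3-[5-(triisopropylsilyloxy)furan-2-yl]propyl}-1,3-dioxolane | CC(C)[Si](C(C)C)(C(C)C)Oc1ccc(CCCC2OCCO2)o1 | intermediate
6 | di-tert-butyl (2S)-5-oxopyrrolidine-1,2-dicarboxylate (Boc-L-pyroglutamic acid tert-butyl ester) | O=C1CC[C@@H](C(=O)OC(C)(C)C)N1C(=O)OC(C)(C)C | starting material
7 | di-tert-butyl (2S)-5-hydroxypyrrolidine-1,2-dicarboxylate (C5 epimers) | OC1CC[C@@H](C(=O)OC(C)(C)C)N1C(=O)OC(C)(C)C | intermediate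
8 | di-tert-butyl (2S)-5-methoxypyrrolidine-1,2-dicarboxylate (C5 epimers) | COC1CC[C@@H](C(=O)OC(C)(C)C)N1C(=O)OC(C)(C)C | intermediate
9 | di-tert-butyl (2S,5S)-5-[(2S)-2-[3-(1,3-dioxolan-2-yl)propyl]-5-oxo-2,5-dihydrofuran-2-yl]pyrrolidine-1,2-dicarboxylate | O1CCOC1CCC[C@]2(C=CC(=O)O2)[C@@H]2CC[C@@H](C(=O)OC(C)(C)C)N2C(=O)OC(C)(C)C | intermediate
10 | lithium enolate of the lactone of 9 after 1,4-hydride addition | O1CCOC1CCC[C@]2(CC=C(O[Li])O2)[C@@H]2CC[C@@H](C(=O)OC(C)(C)C)N2C(=O)OC(C)(C)C | intermediate
11 | di-tert-butyl (2S,5S)-5-[(2S,4R)-2-[3-(1,3-dioxolan-2-yl)propyl]-4-methyl-5-oxooxolan-2-yl]pyrrolidine-1,2-dicarboxylate | O1CCOC1CCC[C@]2(C[C@@H](C)C(=O)O2)[C@@H]2CC[C@@H](C(=O)OC(C)(C)C)N2C(=O)OC(C)(C)C | intermediate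
12 | pyruvic acid | CC(=O)C(=O)O | starting material
13 | (2S,5S)-5-[(2S,4R)-4-methyl-5-oxo-2-(4-oxobutyl)oxolan-2-yl]pyrrolidine-2-carboxylic acid (as TFA salt) | O=CCCC[C@]2(C[C@@H](C)C(=O)O2)[C@@H]2CC[C@@H](C(=O)O)N2 | intermediate
14 | (3S,9S,9aS,11R)-cyclic enamine: 2,3,7,8,9,9a-hexahydro-1H-pyrrolo[1,2-a]azepine-3-carboxylic acid (C5=C6) with the 9-spiro α-methyl-γ-butyrolactone | C1=CCC[C@]2(C[C@@H](C)C(=O)O2)[C@@H]2CC[C@@H](C(=O)O)N12 | intermediate
15 | (3S,5S,9S,9aS,11R)-tetracyclic butenolide-aminal amino acid (target with CO2H in place of the C3 lactone) | CC1=C2CC[C@]3(C[C@@H](C)C(=O)O3)[C@@H]3CC[C@@H](C(=O)O)N3[C@H]2OC1=O | intermediate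
16 | 3-methylfuran-2(5H)-one | CC1=CCOC1=O | starting material
17 | 3-methyl-2-(triisopropylsilyloxy)furan | Cc1ccoc1O[Si](C(C)C)(C(C)C)C(C)C | intermediate
18 | (5S,9S,9aS,11R)-tetracyclic C3=N4 iminium chloride | CC1=C2CC[C@]3(C[C@@H](C)C(=O)O3)[C@@H]3CCC=[N+]3[C@H]2OC1=O.[Cl-] | intermediate
19 | (3S,5S,9S,9aS,11R,14S)-15,16-didehydro target; C3 carries (2S)-4-methyl-5-oxo-2,5-dihydrofuran-2-yl | CC1=C2CC[C@]3(C[C@@H](C)C(=O)O3)[C@@H]3CC[C@@H]([C@@H]4C=C(C)C(=O)O4)N3[C@H]2OC1=O | intermediate
20 | CNP0155196.1, (3S,5S,9S,9aS,11R,14S,16S) | CC1=C2CC[C@]3(C[C@@H](C)C(=O)O3)[C@@H]3CC[C@@H]([C@@H]4C[C@H](C)C(=O)O4)N3[C@H]2OC1=O | target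

**Totals**
Total step count: 9. Longest linear sequence: 7 (steps 1, 2, 4, 5, 6, 8, 9).

**Three steps most likely to fail**

1. Step 6. The enamine/pyruvic acid annulation is untested: the ketone of pyruvic acid may be too weak an electrophile or be consumed by decarboxylative side reactions, and the C5 configuration rests on thermodynamic control. Fallback: setting out from 11, the same TFA unmasking is followed by condensation with glyoxylic acid monohydrate, the electrophile for which this aldehyde/secondary‑amine butenolide synthesis is established, to give the α‑unsubstituted butenolide aminal acid F1. Bromine addition and Et3N‑induced loss of HBr give the α‑bromobutenolide F2, and Stille methylation (Me4Sn, Pd(PPh3)4, CuI, DMF) returns to the route at 15.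

2. Step 8. The N,O‑acetal may not survive POCl3/DMF, or the acid chloride may decarbonylate sluggishly because the nitrogen is less basic; trans/threo selectivity is expected to be only moderate. Fallback: setting out from 15, anodic (Hofer–Moest) decarboxylation in methanol gives the isolable C3‑methoxy N,O‑acetal F3, which is ionised with catalytic TIPSOTf at −78 °C in CH2Cl2 in the presence of 17, as in step 4, returning to the route at 19.

3. Step 5. Hydride delivery to the β‑carbon next to the quaternary centre may be slow or give 1,2‑reduction, and the boron‑bound enolate may methylate poorly. Fallback: setting out from 9, the butenolide is hydrogenated (H2, Pd/C, EtOAc) to the saturated lactone F4, which is deprotonated selectively at the lactone α‑CH2 (LDA, THF, −78 °C) and methylated with MeI on the same open face, returning to the route at 11.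

**Further compounds**
F1 | step 6 | (3S,5S,9S,9aS,11R)-tetracyclic aminal amino acid lacking the butenolide α-methyl group | C1=C2CC[C@]3(C[C@@H](C)C(=O)O3)[C@@H]3CC[C@@H](C(=O)O)N3[C@H]2OC1=O
F2 | step 6 | (3S,5S,9S,9aS,11R)-tetracyclic aminal amino acid with an α-bromobutenolide | BrC1=C2CC[C@]3(C[C@@H](C)C(=O)O3)[C@@H]3CC[C@@H](C(=O)O)N3[C@H]2OC1=O
F3 | step 8 | (5S,9S,9aS,11R)-3-methoxy tetracyclic N,O-acetal (C3 epimers) | CC1=C2CC[C@]3(C[C@@H](C)C(=O)O3)[C@@H]3CCC(OC)N3[C@H]2OC1=O
F4 | step 5 | di-tert-butyl (2S,5S)-5-[(2S)-2-[3-(1,3-dioxolan-2-yl)propyl]-5-oxooxolan-2-yl]pyrrolidine-1,2-dicarboxylate | O1CCOC1CCC[C@]2(CCC(=O)O2)[C@@H]2CC[C@@H](C(=O)OC(C)(C)C)N2C(=O)OC(C)(C)C
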